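A direct plan would acylate the dianion of the bis-allyl ether of phloroacetophenone A1 with 3,4-bis(benzyloxy)benzoyl chloride A2 to the 1,3-diketone A3, oxidise the central carbon of A3 with peroxydisulfate to the sulfatoxy diketone A4, cyclodehydrate to the flavonol 3-sulfate A5, then deallylate, sulfate O7, debenzylate and acidify.
Its weakest operations would be:
(a) the persulfate C–O bond formation: it has no precedent on a β-diketonate, and para-hydroxylation of the free phenol and radical attack on allyl and benzyl ethers would compete;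
(b) the cyclodehydration of A4: the ring closure would be left to chance, because displacement of sulfate by the phenol (five-membered ring) or plain loss of sulfate could outrun pyranone formation;
(c) the allyl traffic on ring A: partial allylation of a triol and later double deallylation would spend two steps without gain, and every step after A5 would handle a salt.

**Plan of the new route**
Retrosynthesis: both S–O bonds are cut last (kept as neutral trichloroethyl diesters); ring A is then cut at C4a–C5, C5–C6, C7–C8 and C8–C8a to tert-butoxyacetylene and a 6-diazoacetyl-4-pyranone; C2–C1' is cut to a Suzuki pair; the rest is kojic acid.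
Rings arise in the order C (bought), B (attached), A (built last by a Wolff rearrangement/[2+2]/4π-opening/6π-electrocyclisation cascade).
Enabling feature: ring A carries oxygen at C5 and C7 and hydrogen at C6 and C8, and is fused at C4a–C8a to a 4-pyranone in which C4a is a C–H and C8a bears O1. A dienylketene C5(=O)=C6–C7(OR)=C8–C8a=C4a can therefore close only onto C4a and aromatise by one proton shift; ring C with O3 next to C4=O is the 5-hydroxy-4-pyranone of kojic acid.
Hence O3 is never introduced by oxidation, no pyranone closure is needed, O5 (free OH) and O7 (ether) emerge differentiated without selective alkylation of a triol, and no salt is handled before the last step.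

Key step: step 7

Assumption: the flavonol core is to be built, so quercetin and its glycosides are not used as starting materials; the target is isolated as the free bis(hydrogen sulfate) as drawn, liberated cold from its ammonium salt.

Step 1
Reactants: 1 kojic acid [5-hydroxy-2-(hydroxymethyl)-4H-pyran-4-one]
Product: 2 6-bromokojic acid [2-bromo-3-hydroxy-6-(hydroxymethyl)-4H-pyran-4-one]
Conditions: NBS (1.05 equiv), MeCN, 0 °C to rt, dark
Reagents that add atoms: N-bromosuccinimide, O=C1CCC(=O)N1Br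
Why: Electrophilic bromination of the enolic 5-hydroxy-4-pyranone should occur at C6, the carbon ortho to the free hydroxyl, where kojic acid also undergoes Mannich, aldol and azo coupling reactions.

Step 2
Reactants: 2 6-bromokojic acid
Product: 3 2-bromo-6-(hydroxymethyl)-3-[(4-methoxybenzyl)oxy]-4H-pyran-4-one
Conditions: 4-methoxybenzyl chloride (1.1 equiv), K2CO3 (1.5 equiv), DMF, rt
Reagents that add atoms: 4-methoxybenzyl chloride, COc1ccc(CCl)cc1
Why: Williamson ether synthesis; carbonate deprotonates only the acidic enolic hydroxyl, so the primary alcohol should stay free.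

Step 3
Reactants: 3 2-bromo-6-(hydroxymethyl)-3-[(4-methoxybenzyl)oxy]-4H-pyran-4-one; 4 3,4-bis(benzyloxy)phenylboronic acid
Product: 5 2-[3,4-bis(benzyloxy)phenyl]-6-(hydroxymethyl)-3-[(4-methoxybenzyl)oxy]-4H-pyran-4-one
Conditions: 4 (1.3 equiv), Pd(dppf)Cl2 (5 mol %), K2CO3 (2.5 equiv), 1,4-dioxane/H2O 5:1, 80 °C, Ar
Reagents that add atoms: none
Why: Suzuki–Miyaura coupling; zerovalent palladium should insert readily into the C–Br bond of the 2-bromo-4-pyranone (a vinylogous acyl bromide), and the free alcohol and the ethers are inert.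

Step 4
Reactants: 5 2-[3,4-bis(benzyloxy)phenyl]-6-(hydroxymethyl)-3-[(4-methoxybenzyl)oxy]-4H-pyran-4-one
Product: 6 6-[3,4-bis(benzyloxy)phenyl]-5-[(4-methoxybenzyl)oxy]-4-oxo-4H-pyran-2-carboxylic acid
Conditions: TEMPO (0.2 equiv), PhI(OAc)2 (2.2 equiv), MeCN/H2O 1:1, rt
Reagents that add atoms: water, O
Why: Oxoammonium (TEMPO) oxidation of the primary alcohol through the aldehyde hydrate to the carboxylic acid, giving a protected 6-aryl comenic acid; benzyl-type ethers should be untouched.

Step 5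
Reactants: 6 6-[3,4-bis(benzyloxy)phenyl]-5-[(4-methoxybenzyl)oxy]-4-oxo-4H-pyran-2-carboxylic acid
Product: 8 2-[3,4-bis(benzyloxy)phenyl]-6-(diazoacetyl)-3-[(4-methoxybenzyl)oxy]-4H-pyran-4-one, via isobutyl carbonic mixed anhydride 7 (not isolated)
Conditions: i-BuOCOCl (1.1 equiv), N-methylmorpholine (1.1 equiv), THF, −15 °C; then CH2N2 (ca. 3 equiv, Et2O), −15 °C to rt, dark
Reagents that add atoms: diazomethane, C=[N+]=[N-]
Why: First half of the Arndt–Eistert sequence; diazomethane is acylated by the mixed carbonic anhydride and the departing isobutyl carbonate takes up the proton.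

Step 6
Reactants: 9 trichloroethylene
Product: 13 tert-butoxyacetylene (tert-butyl ethynyl ether), via tert-butyl (E)-1,2-dichlorovinyl ether 10 (not isolated), via tert-butoxy(chloro)acetylene 11 (not isolated), via lithium tert-butoxyacetylide 12 (not isolated)
Conditions: KOt-Bu (1.0 equiv), THF, −78 °C to rt; n-BuLi (2.2 equiv), −78 to −40 °C; MeOH (1.1 equiv), −78 °C; cold aqueous wash; kept below 0 °C as a titrated solution
Reagents that add atoms: potassium tert-butoxide, CC(C)(C)[O-].[K+]
Why: Alkoxide/trichloroethylene route to alkynyl ethers; net vinylic substitution gives the dichlorovinyl ether, n-butyllithium effects dehydrochlorination and chlorine–lithium exchange, and protonation liberates the ynol ether, which is kept cold because it loses isobutene on warming.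

Step 7
Reactants: 8 2-[3,4-bis(benzyloxy)phenyl]-6-(diazoacetyl)-3-[(4-methoxybenzyl)oxy]-4H-pyran-4-one; 13 tert-butoxyacetylene
Product: 18 2-[3,4-bis(benzyloxy)phenyl]-7-tert-butoxy-5-hydroxy-3-[(4-methoxybenzyl)oxy]-4H-chromen-4-one, via pyranonylketene 14 (not isolated), via 4-pyranonyl-3-tert-butoxycyclobutenone 15 (not isolated), via dienylketene 16 (not isolated), via 4aH-chromene-4,5-dione tautomer 17 (not isolated)
Conditions: 13 (4 equiv), ClCH2CH2Cl (0.03 M), hν (405 nm LED), 10–15 °C, Ar; concentrate cold (removes excess 13); toluene, 90 °C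
Reagents that add atoms: none
Why: Irradiation into the weak n→π* band of the diazo ketone triggers a Wolff rearrangement in which the pyranonyl carbon migrates to the diazo carbon (new bond C8–C8a) and gives ketene 14; the polarised ynol ether 13 then adds in a regioselective [2+2] cycloaddition, its nucleophilic CH carbon to the ketene carbonyl carbon (C5–C6) and its oxygen-bearing carbon to the ketene α-carbon (C7–C8), to give cyclobutenone 15. On warming, 15 opens in a reversible conrotatory 4π-electrocyclic reaction to dienylketene 16, and ring A closes by a disrotatory 6π-electrocyclisation between the ketene carbon C5 and the pyranone C–H carbon C4a; enolisation of 17 then makes ring A aromatic, with the ketene oxygen as the free, chelated C5–OH and the ynol ether oxygen as the C7 tert-butyl ether. The closest known reaction type is the Danheiser benzannulation in its diazo ketone (photochemical Wolff) form with alkoxy- and siloxyalkynes, which annulates a resorcinol ring onto the double bond of alkenyl, aryl and heteroaryl diazo ketones. No stereocentre survives: the centres of 15 and 17 are transient and racemic. The step needs regioselectivity in the [2+2] (secured by the polarity of the ynol ether, which places O7 meta to O5) and a single site of ring closure (secured by ring C, where the other neighbour of C8a is O1). It also needs chemoselective excitation: 405 nm light should be absorbed by the diazo ketone but not by the 3-alkoxy-2-aryl-4-pyranone, and the ynol ether is removed before heating so that its thermal cleavage to ketene cannot acylate the new phenol.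

Step 8
Reactants: 18 2-[3,4-bis(benzyloxy)phenyl]-7-tert-butoxy-5-hydroxy-3-[(4-methoxybenzyl)oxy]-4H-chromen-4-one
Product: 19 2-[3,4-bis(benzyloxy)phenyl]-3,5,7-trihydroxy-4H-chromen-4-one (3',4'-di-O-benzylquercetin)
Conditions: TFA/CH2Cl2 1:4, Et3SiH (6 equiv), 0 °C to rt
Reagents that add atoms: none
Why: Acidolysis of the 4-methoxybenzyl and tert-butyl aryl ethers with triethylsilane as cation trap (ionic hydrogenation of the 4-methoxybenzyl cation); benzyl ethers should survive.

Step 9
Reactants: 19 2-[3,4-bis(benzyloxy)phenyl]-3,5,7-trihydroxy-4H-chromen-4-one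
Product: 20 2-[3,4-bis(benzyloxy)phenyl]-5-hydroxy-4-oxo-4H-chromene-3,7-diyl bis(2,2,2-trichloroethyl) bis(sulfate)
Conditions: Cl3CCH2OSO2Cl (2.4 equiv), Et3N (3 equiv), DMAP (0.2 equiv), THF, 0 °C to rt
Reagents that add atoms: 2,2,2-trichloroethyl chlorosulfate, ClS(=O)(=O)OCC(Cl)(Cl)Cl
Why: O-sulfonylation of the two acidic hydroxyls (O7 phenol and O3 enol) with a chlorosulfate ester under DMAP catalysis; the C5–OH is hydrogen-bonded to C4=O and should stay free, and the neutral diester can be purified on silica.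

Step 10
Reactants: 20 2-[3,4-bis(benzyloxy)phenyl]-5-hydroxy-4-oxo-4H-chromene-3,7-diyl bis(2,2,2-trichloroethyl) bis(sulfate)
Product: 22 quercetin 3,7-di-O-sulfate [2-(3,4-dihydroxyphenyl)-5-hydroxy-4-oxo-4H-chromene-3,7-diyl bis(hydrogen sulfate)], via diammonium quercetin 3,7-disulfate 21 (not isolated)
Conditions: 10 % Pd/C, HCO2NH4 (10 equiv), MeOH/THF 3:1, rt to 35 °C, Ar; filter, evaporate; 1 M HCl (2.0 equiv), 0 °C; Sephadex LH-20 (MeOH/H2O, 4 °C); lyophilise
Reagents that add atoms: none
Why: Reductive β-elimination of the trichloroethyl groups and transfer hydrogenolysis of the benzyl ethers on palladium with formate as reductant should unmask both sulfate monoesters and the catechol in one operation, and cold acid–base exchange gives the free acid.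

**Compound list**
1 | kojic acid [5-hydroxy-2-(hydroxymethyl)-4H-pyran-4-one] | OCc1cc(=O)c(O)co1 | starting material
2 | 6-bromokojic acid [2-bromo-3-hydroxy-6-(hydroxymethyl)-4H-pyran-4-one] | OCc1cc(=O)c(O)c(Br)o1 | intermediate
3 | 2-bromo-6-(hydroxymethyl)-3-[(4-methoxybenzyl)oxy]-4H-pyran-4-one | OCc1cc(=O)c(OCc2ccc(OC)cc2)c(Br)o1 | intermediate
4 | 3,4-bis(benzyloxy)phenylboronic acid | OB(O)c1ccc(OCc2ccccc2)c(OCc2ccccc2)c1 | starting material
5 | 2-[3,4-bis(benzyloxy)phenyl]-6-(hydroxymethyl)-3-[(4-methoxybenzyl)oxy]-4H-pyran-4-one | OCc1cc(=O)c(OCc2ccc(OC)cc2)c(-c2ccc(OCc3ccccc3)c(OCc3ccccc3)c2)o1 | intermediate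
6 | 6-[3,4-bis(benzyloxy)phenyl]-5-[(4-methoxybenzyl)oxy]-4-oxo-4H-pyran-2-carboxylic acid | OC(=O)c1cc(=O)c(OCc2ccc(OC)cc2)c(-c2ccc(OCc3ccccc3)c(OCc3ccccc3)c2)o1 | intermediate
7 | 6-[3,4-bis(benzyloxy)phenyl]-5-[(4-methoxybenzyl)oxy]-4-oxo-4H-pyran-2-carboxylic isobutyl carbonic anhydride (not isolated) | CC(C)COC(=O)OC(=O)c1cc(=O)c(OCc2ccc(OC)cc2)c(-c2ccc(OCc3ccccc3)c(OCc3ccccc3)c2)o1 | intermediate
8 | 2-[3,4-bis(benzyloxy)phenyl]-6-(diazoacetyl)-3-[(4-methoxybenzyl)oxy]-4H-pyran-4-one | [N-]=[N+]=CC(=O)c1cc(=O)c(OCc2ccc(OC)cc2)c(-c2ccc(OCc3ccccc3)c(OCc3ccccc3)c2)o1 | intermediate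
9 | trichloroethylene | ClC=C(Cl)Cl | starting material
10 | tert-butyl (E)-1,2-dichlorovinyl ether (not isolated) | CC(C)(C)O/C(Cl)=C\Cl | intermediate
11 | tert-butoxy(chloro)acetylene (not isolated) | CC(C)(C)OC#CCl | intermediate
12 | lithium tert-butoxyacetylide (not isolated) | CC(C)(C)OC#C[Li] | intermediate
13 | tert-butoxyacetylene (tert-butyl ethynyl ether) | CC(C)(C)OC#C | intermediate
14 | {6-[3,4-bis(benzyloxy)phenyl]-5-[(4-methoxybenzyl)oxy]-4-oxo-4H-pyran-2-yl}ketene (not isolated) | O=C=Cc1cc(=O)c(OCc2ccc(OC)cc2)c(-c2ccc(OCc3ccccc3)c(OCc3ccccc3)c2)o1 | intermediate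
15 | 4-{6-[3,4-bis(benzyloxy)phenyl]-5-[(4-methoxybenzyl)oxy]-4-oxo-4H-pyran-2-yl}-3-tert-butoxycyclobut-2-en-1-one (racemic; not isolated) | O=C1C=C(OC(C)(C)C)C1c1cc(=O)c(OCc2ccc(OC)cc2)c(-c2ccc(OCc3ccccc3)c(OCc3ccccc3)c2)o1 | intermediate
16 | (3E)-4-{6-[3,4-bis(benzyloxy)phenyl]-5-[(4-methoxybenzyl)oxy]-4-oxo-4H-pyran-2-yl}-3-tert-butoxybuta-1,3-dien-1-one (not isolated) | O=C=C/C(OC(C)(C)C)=C\c1cc(=O)c(OCc2ccc(OC)cc2)c(-c2ccc(OCc3ccccc3)c(OCc3ccccc3)c2)o1 | intermediate
17 | 2-[3,4-bis(benzyloxy)phenyl]-7-tert-butoxy-3-[(4-methoxybenzyl)oxy]-4aH-chromene-4,5-dione (racemic; not isolated) | O=C1C=C(OC(C)(C)C)C=C2OC(-c3ccc(OCc4ccccc4)c(OCc4ccccc4)c3)=C(OCc3ccc(OC)cc3)C(=O)C12 | intermediate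
18 | 2-[3,4-bis(benzyloxy)phenyl]-7-tert-butoxy-5-hydroxy-3-[(4-methoxybenzyl)oxy]-4H-chromen-4-one | O=c1c(OCc2ccc(OC)cc2)c(-c2ccc(OCc3ccccc3)c(OCc3ccccc3)c2)oc2cc(OC(C)(C)C)cc(O)c12 | intermediate
19 | 2-[3,4-bis(benzyloxy)phenyl]-3,5,7-trihydroxy-4H-chromen-4-one (3',4'-di-O-benzylquercetin) | O=c1c(O)c(-c2ccc(OCc3ccccc3)c(OCc3ccccc3)c2)oc2cc(O)cc(O)c12 | intermediate
20 | 2-[3,4-bis(benzyloxy)phenyl]-5-hydroxy-4-oxo-4H-chromene-3,7-diyl bis(2,2,2-trichloroethyl) bis(sulfate) | O=c1c(OS(=O)(=O)OCC(Cl)(Cl)Cl)c(-c2ccc(OCc3ccccc3)c(OCc3ccccc3)c2)oc2cc(OS(=O)(=O)OCC(Cl)(Cl)Cl)cc(O)c12 | intermediate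
21 | diammonium 2-(3,4-dihydroxyphenyl)-5-hydroxy-4-oxo-4H-chromene-3,7-diyl bis(sulfate) (not isolated) | O=c1c(OS(=O)(=O)[O-])c(-c2ccc(O)c(O)c2)oc2cc(OS(=O)(=O)[O-])cc(O)c12.[NH4+].[NH4+] | intermediate
22 | quercetin 3,7-di-O-sulfate | O=c1c(OS(=O)(=O)O)c(-c2ccc(O)c(O)c2)oc2cc(OS(=O)(=O)O)cc(O)c12 | target

**Step count**
Total: 10 steps. Longest linear sequence: 9 steps (steps 1–5 and 7–10 from kojic acid); step 6 is a one-step branch.

**Steps most likely to fail**

Step 7. The ketene may dimerise, or the alkoxypyranone chromophore may react photochemically, before the [2+2] with a thermally fragile ynol ether takes place. The fallback needs neither light in the ring-forming step nor an ynol ether. It sets out from 8: Wolff rearrangement with silver benzoate (PhCO2Ag) and Et3N in THF/H2O (Arndt–Eistert homologation through ketene 14) should give 2-{6-[3,4-bis(benzyloxy)phenyl]-5-[(4-methoxybenzyl)oxy]-4-oxo-4H-pyran-2-yl}acetic acid F1. Coupling with Meldrum's acid (EDC·HCl, DMAP, CH2Cl2) should give the acyl Meldrum's acid 5-(2-{6-[3,4-bis(benzyloxy)phenyl]-5-[(4-methoxybenzyl)oxy]-4-oxo-4H-pyran-2-yl}-1-hydroxyethylidene)-2,2-dimethyl-1,3-dioxane-4,6-dione F2. Thermolysis in dilute toluene at 110 °C releases acetone and CO2 and forms the acylketene 4-{6-[3,4-bis(benzyloxy)phenyl]-5-[(4-methoxybenzyl)oxy]-4-oxo-4H-pyran-2-yl}-3-oxobut-1-en-1-one F3. Its ketene carbon should acylate C4a, the thermal acylketene C-acylation that underlies flavone syntheses from phloroglucinol and β-keto esters, to give 2-[3,4-bis(benzyloxy)phenyl]-5,7-dihydroxy-3-[(4-methoxybenzyl)oxy]-4H-chromen-4-one F4. TFA/Et3SiH then removes the 4-methoxybenzyl group, and the route is rejoined at 19.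

Step 10. Chloride released from the trichloroethyl groups may poison the palladium surface and leave benzyl ethers in place, or S–O cleavage may accompany the reduction. The fallback separates the two deprotections and uses no palladium. It sets out from 20: BCl3 with pentamethylbenzene in CH2Cl2 at −78 °C should cleave the benzyl ethers to 2-(3,4-dihydroxyphenyl)-5-hydroxy-4-oxo-4H-chromene-3,7-diyl bis(2,2,2-trichloroethyl) bis(sulfate) F5. Zinc dust and HCO2NH4 in MeOH then remove the trichloroethyl groups by reductive elimination, and the route is rejoined at 21, which is acidified as in step 10.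

Step 8. The 4-methoxybenzyl cation may re-alkylate C6 or C8 of the electron-rich ring A before it is trapped. The fallback removes this group oxidatively, so no free benzylic cation is formed. It sets out from 18: DDQ in CH2Cl2/pH 7 buffer should give 2-[3,4-bis(benzyloxy)phenyl]-7-tert-butoxy-3,5-dihydroxy-4H-chromen-4-one F6. Brief TFA/CH2Cl2 with Et3SiH then cleaves only the tert-butyl ether, and the route is rejoined at 19.

**Further compounds**
F1 | step 7 | 2-{6-[3,4-bis(benzyloxy)phenyl]-5-[(4-methoxybenzyl)oxy]-4-oxo-4H-pyran-2-yl}acetic acid | OC(=O)Cc1cc(=O)c(OCc2ccc(OC)cc2)c(-c2ccc(OCc3ccccc3)c(OCc3ccccc3)c2)o1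
F2 | step 7 | 5-(2-{6-[3,4-bis(benzyloxy)phenyl]-5-[(4-methoxybenzyl)oxy]-4-oxo-4H-pyran-2-yl}-1-hydroxyethylidene)-2,2-dimethyl-1,3-dioxane-4,6-dione | CC1(C)OC(=O)C(=C(O)Cc2cc(=O)c(OCc3ccc(OC)cc3)c(-c3ccc(OCc4ccccc4)c(OCc4ccccc4)c3)o2)C(=O)O1
F3 | step 7 | 4-{6-[3,4-bis(benzyloxy)phenyl]-5-[(4-methoxybenzyl)oxy]-4-oxo-4H-pyran-2-yl}-3-oxobut-1-en-1-one | O=C=CC(=O)Cc1cc(=O)c(OCc2ccc(OC)cc2)c(-c2ccc(OCc3ccccc3)c(OCc3ccccc3)c2)o1
F4 | step 7 | 2-[3,4-bis(benzyloxy)phenyl]-5,7-dihydroxy-3-[(4-methoxybenzyl)oxy]-4H-chromen-4-one | O=c1c(OCc2ccc(OC)cc2)c(-c2ccc(OCc3ccccc3)c(OCc3ccccc3)c2)oc2cc(O)cc(O)c12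
F5 | step 10 | 2-(3,4-dihydroxyphenyl)-5-hydroxy-4-oxo-4H-chromene-3,7-diyl bis(2,2,2-trichloroethyl) bis(sulfate) | O=c1c(OS(=O)(=O)OCC(Cl)(Cl)Cl)c(-c2ccc(O)c(O)c2)oc2cc(OS(=O)(=O)OCC(Cl)(Cl)Cl)cc(O)c12
F6 | step 8 | 2-[3,4-bis(benzyloxy)phenyl]-7-tert-butoxy-3,5-dihydroxy-4H-chromen-4-one | O=c1c(O)c(-c2ccc(OCc3ccccc3)c(OCc3ccccc3)c2)oc2cc(OC(C)(C)C)cc(O)c12
A1 | direct plan | 1-[2-hydroxy-4,6-bis(allyloxy)phenyl]ethan-1-one | CC(=O)c1c(O)cc(OCC=C)cc1OCC=C
A2 | direct plan | 3,4-bis(benzyloxy)benzoyl chloride | ClC(=O)c1ccc(OCc2ccccc2)c(OCc2ccccc2)c1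
A3 | direct plan | 1-[2-hydroxy-4,6-bis(allyloxy)phenyl]-3-[3,4-bis(benzyloxy)phenyl]propane-1,3-dione | O=C(CC(=O)c1ccc(OCc2ccccc2)c(OCc2ccccc2)c1)c1c(O)cc(OCC=C)cc1OCC=C
A4 | direct plan | potassium 1-[3,4-bis(benzyloxy)phenyl]-3-[2-hydroxy-4,6-bis(allyloxy)phenyl]-1,3-dioxopropan-2-yl sulfate (racemic) | O=C(C(OS(=O)(=O)[O-])C(=O)c1ccc(OCc2ccccc2)c(OCc2ccccc2)c1)c1c(O)cc(OCC=C)cc1OCC=C.[K+]
A5 | direct plan | potassium 5,7-bis(allyloxy)-2-[3,4-bis(benzyloxy)phenyl]-4-oxo-4H-chromen-3-yl sulfate | O=c1c(OS(=O)(=O)[O-])c(-c2ccc(OCc3ccccc3)c(OCc3ccccc3)c2)oc2cc(OCC=C)cc(OCC=C)c12.[K+]
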